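**Plan**
Numbering: C1 = ester C=O, C2 = its CH2, C3–C6 = the four carbons of the 1,2-dioxane (O2 on C3, O1 on C6), C7–C10 = the first four side-chain carbons.
Retrosynthesis: put a CO2H helper on C7 and cut C6–C7. Then cut ring bonds O2–C3 and O1–C6 (back to an acyclic alkene mesylate, O3 and MeOH), then C2–C3 and C4–C5. In the chain, cut C8–Et, C7=C8 and C10–Me.
Enabling feature: C6 is the fully substituted ring carbon bonded to peroxide oxygen O1. A 6-methoxy-1,2-dioxane therefore ionises to a planar ring peroxycarbenium ion (C6=O1+). C7 becomes a π-nucleophile as the ketene acetal of the homologous acid, and the extra carboxyl later leaves as CO2.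
Forward: the ring is made first (ozonolysis in MeOH gives the C6 hydroperoxyketal, 6-exo-tet SN2 closes O2–C3). The chain is built separately by two conjugate additions, the halves are joined at C6–C7, and decarboxylation comes last.
Stereochemistry: C4 from an auxiliary alkylation; C3 from a catalyst-controlled propargylation followed by inversion; C10 and C8 from Cu/Josiphos conjugate additions; C6 from axial attack on the ring cation (both anomers converge, and the C7 epimers are erased).

Key step: step 18

Assumption: 2-(bromomethyl)but-1-ene is treated as a catalogue compound, and in steps 5, 12 and 15 the catalyst enantiomer used is the one that attacks the face stated there.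

Step 1
Reactants: 1 (R)-4-benzyl-1,3-oxazolidin-2-one; 2 butanoyl chloride
Product: 3 (R)-4-benzyl-3-butanoyl-1,3-oxazolidin-2-one
Conditions: n-BuLi, THF, −78 °C; then 2, −78 → 0 °C
Reagents that add atoms: none
Why: N-acylation of the lithiated oxazolidinone by an acid chloride is the standard entry to the Evans imide and touches no stereocenter.

Step 2
Reactants: 3 (R)-4-benzyl-3-butanoyl-1,3-oxazolidin-2-one; 4 2-(bromomethyl)but-1-ene
Product: 5 (R)-4-benzyl-3-[(2S)-2-ethyl-4-methylidenehexanoyl]-1,3-oxazolidin-2-one
Conditions: NaHMDS, THF, −78 °C; then 4, −78 → −40 °C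
Reagents that add atoms: none
Why: Evans asymmetric alkylation, in which the chelated (Z)-sodium enolate takes up the reactive allylic bromide on the face opposite to the benzyl group and so sets C4 as S.

Step 3
Reactants: 5 (R)-4-benzyl-3-[(2S)-2-ethyl-4-methylidenehexanoyl]-1,3-oxazolidin-2-one
Product: 6 (2S)-2-ethyl-4-methylidenehexan-1-ol
Conditions: LiBH4, Et2O, H2O (1 equiv), 0 °C
Reagents that add atoms: none
Why: Reductive cleavage of the N-acyl oxazolidinone with LiBH4 releases the primary alcohol without epimerisation at C4 and leaves the 1,1-disubstituted alkene untouched.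

Step 4
Reactants: 6 (2S)-2-ethyl-4-methylidenehexan-1-ol
Product: 7 (2S)-2-ethyl-4-methylidenehexanal
Conditions: Dess–Martin periodinane, CH2Cl2, 0 °C → rt; used at once
Reagents that add atoms: none
Why: Dess–Martin oxidation is neutral and fast, so the α-stereocenter C4 of the aldehyde should not epimerise.

Step 5
Reactants: 7 (2S)-2-ethyl-4-methylidenehexanal; 8 allenylboronic acid pinacol ester
Product: 9 (4R,5S)-5-ethyl-7-methylidenenon-1-yn-4-ol
Conditions: TRIP chiral phosphoric acid (10 mol %), 4 Å MS, toluene, −20 °C; aqueous work-up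
Reagents that add atoms: none
Why: Chiral-phosphoric-acid-catalysed propargylboration (SE2′ of the allenylboronate through a closed six-membered transition state) adds to the Re face of the aldehyde under catalyst control. This sets C3 as R, because Et and CH2C(=CH2)Et on C4 exert almost no substrate bias.

Step 6
Reactants: 9 (4R,5S)-5-ethyl-7-methylidenenon-1-yn-4-ol
Product: 10 (4R,5S)-5-ethyl-7-methylidenenon-1-yn-4-yl methanesulfonate
Conditions: MsCl, Et3N, CH2Cl2, 0 °C
Reagents that add atoms: methanesulfonyl chloride CS(=O)(=O)Cl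
Why: O-sulfonylation turns the C3 hydroxyl into a leaving group with retention, and no carbonyl sits β to it that could provoke E1cB loss.

Step 7
Reactants: 10 (4R,5S)-5-ethyl-7-methylidenenon-1-yn-4-yl methanesulfonate
Product: 11 (4R,5S)-5-ethyl-7-hydroperoxy-7-methoxynon-1-yn-4-yl methanesulfonate (both epimers at C6 of the target numbering)
Conditions: O3, CH2Cl2/MeOH, −78 °C, Sudan Red end-point indicator, no reductive work-up
Reagents that add atoms: ozone [O-][O+]=O; methanol CO
Why: Ozonolysis in a participating solvent (Criegee mechanism) cleaves the electron-rich 1,1-dialkyl alkene far faster than the alkyne. It gives the more substituted carbonyl oxide at C6 plus formaldehyde, and MeOH traps the carbonyl oxide as the hydroperoxyketal.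

Step 8
Reactants: 11 (4R,5S)-5-ethyl-7-hydroperoxy-7-methoxynon-1-yn-4-yl methanesulfonate
Product: 12 (3S,4S)-4,6-diethyl-6-methoxy-3-(prop-2-yn-1-yl)-1,2-dioxane (both C6 anomers)
Conditions: KOt-Bu (1.05 equiv), 18-crown-6 (cat.), toluene, 0 °C → rt
Reagents that add atoms: none
Why: Intramolecular alkylation of a hydroperoxyketal by a secondary sulfonate (6-exo-tet SN2) closes the 1,2-dioxane with clean inversion at C3 (3R → 3S). This gives the 3,4-cis relationship, and the C6 anomers need no control.

Step 9
Reactants: 12 (3S,4S)-4,6-diethyl-6-methoxy-3-(prop-2-yn-1-yl)-1,2-dioxane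
Product: 13 2-[(3S,4S)-4,6-diethyl-6-methoxy-1,2-dioxan-3-yl]acetic acid
Conditions: RuCl3·xH2O (5 mol %), NaIO4, MeCN/EtOAc/H2O, 0 °C
Reagents that add atoms: sodium periodate [Na+].[O-]I(=O)(=O)=O; water O
Why: RuO4-catalysed oxidative cleavage of a terminal alkyne gives the acid shortened by one carbon, and dialkyl peroxides are already at the oxidation level that such oxidants tolerate.

Step 10
Reactants: 13 2-[(3S,4S)-4,6-diethyl-6-methoxy-1,2-dioxan-3-yl]acetic acid
Product: 14 methyl 2-[(3S,4S)-4,6-diethyl-6-methoxy-1,2-dioxan-3-yl]acetate (both C6 anomers)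
Conditions: TMSCHN2, toluene/MeOH, 0 °C
Reagents that add atoms: (trimethylsilyl)diazomethane C[Si](C)(C)C=[N+]=[N-]
Why: Esterification with a diazoalkane needs no base, so retro-oxa-Michael opening of the β-peroxy ester and loss of C3 integrity are avoided.

Step 11
Reactants: 15 (E)-hept-2-enoic acid
Product: 16 S-ethyl (E)-hept-2-enethioate
Conditions: EtSH, DCC, DMAP (cat.), CH2Cl2, 0 °C
Reagents that add atoms: ethanethiol CCS
Why: Steglich-type thioesterification gives the α,β-unsaturated thioester, the acceptor class that takes up MeMgBr cleanly in the next step.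

Step 12
Reactants: 16 S-ethyl (E)-hept-2-enethioate
Product: 17 S-ethyl (3S)-3-methylheptanethioate
Conditions: MeMgBr, CuBr·SMe2 (2 mol %), Josiphos SL-J001 (2.4 mol %), t-BuOMe, −75 °C; then H2O
Reagents that add atoms: methylmagnesium bromide C[Mg]Br
Why: Copper/ferrocenyl-diphosphine-catalysed asymmetric conjugate addition of a Grignard reagent to an unsaturated thioester delivers methyl to the Si face of the β-carbon and sets C10 as S.

Step 13
Reactants: 17 S-ethyl (3S)-3-methylheptanethioate
Product: 18 (3S)-3-methylheptanal
Conditions: DIBAL-H, CH2Cl2, −65 °C; Rochelle salt work-up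
Reagents that add atoms: none
Why: Partial reduction of a thioester stops at the aluminium hemithioacetal and gives the aldehyde on work-up, and the β-stereocenter cannot epimerise.

Step 14
Reactants: 18 (3S)-3-methylheptanal
Product: 19 methyl (2E,5S)-5-methylnon-2-enoate
Conditions: Ph3P=CHCO2Me, CH2Cl2, rt
Reagents that add atoms: methyl (triphenylphosphoranylidene)acetate COC(=O)C=P(c1ccccc1)(c1ccccc1)c1ccccc1
Why: The Wittig reaction of a stabilised ylide gives the (E)-enoate and brings in C7 together with the carboxyl carbon that serves three times: as acceptor, as activator of C7 and as leaving CO2.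

Step 15
Reactants: 19 methyl (2E,5S)-5-methylnon-2-enoate
Product: 20 methyl (3S,5S)-3-ethyl-5-methylnonanoate
Conditions: EtMgBr, CuBr·SMe2 (2 mol %), Josiphos SL-J001 (same enantiomer as in step 12), t-BuOMe, −75 °C; then H2O
Reagents that add atoms: ethylmagnesium bromide CC[Mg]Br
Why: The same copper-catalysed asymmetric conjugate addition places ethyl on the Si face of the β-carbon under catalyst control. It sets C8 as S, as in iterative 1,3-syn deoxypropionate syntheses.

Step 16
Reactants: 20 methyl (3S,5S)-3-ethyl-5-methylnonanoate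
Product: 21 (3S,5S)-3-ethyl-5-methylnonanoic acid
Conditions: LiOH, THF/MeOH/H2O, rt; then 1 M HCl
Reagents that add atoms: lithium hydroxide [Li+].[OH-]
Why: Plain saponification, in which neither stereocenter is α to the carbonyl and so neither is at risk.

Step 17
Reactants: 21 (3S,5S)-3-ethyl-5-methylnonanoic acid
Product: 22 (3S,5S)-3-ethyl-5-methyl-1,1-bis(trimethylsilyloxy)non-1-ene
Conditions: LDA (2.2 equiv), THF, −78 → 0 °C; TMSCl (2.5 equiv), −78 °C → rt; filtration under Ar, used crude
Reagents that add atoms: chlorotrimethylsilane C[Si](C)(C)Cl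
Why: Double O-silylation of the carboxylic acid dianion gives the bis-silyl ketene acetal. C-silylation is disfavoured by the sec-alkyl group on C7, and C8 is not deprotonated.

Step 18
Reactants: 14 methyl 2-[(3S,4S)-4,6-diethyl-6-methoxy-1,2-dioxan-3-yl]acetate; 22 (3S,5S)-3-ethyl-5-methyl-1,1-bis(trimethylsilyloxy)non-1-ene
Product: 25 (3S,5S)-2-[(3R,5S,6S)-3,5-diethyl-6-(2-methoxy-2-oxoethyl)-1,2-dioxan-3-yl]-3-ethyl-5-methylnonanoic acid (both epimers at the carboxyl-bearing carbon C7), via peroxycarbenium triflate 23 (not isolated), via trimethylsilyl ester 24 (not isolated)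
Conditions: 22 (2 equiv), TMSOTf (0.3 equiv), CH2Cl2, −78 → −40 °C; pH 7 buffer work-up
Reagents that add atoms: none
Why: TMSOTf silylates the exocyclic methoxy oxygen of either C6 anomer of 14 (an ether oxygen is more Lewis basic than the ring peroxide oxygens) and MeOSiMe3 leaves with help from the O1 lone pair, so both anomers funnel into the one planar peroxycarbenium ion 23. C7 of ketene acetal 22 then attacks C6 through an open transition state, the silyl group returns to triflate, and silyl ester 24 is hydrolysed to 25 on work-up; the closest known reaction type is the Lewis-acid-mediated, Mukaiyama-type substitution of acyclic and cyclic peroxyketals (3-alkoxy-1,2-dioxolanes and -dioxanes) by silyl ketene acetals, silyl enol ethers and allylsilanes. No ring is closed and the dioxane stays intact. C6 is controlled by the ring: in the half-chair with the C4 ethyl pseudoequatorial the nucleophile enters on the axial trajectory that leads directly to a chair, on the face opposite to the pseudoaxial C3 side chain, whereas the other half-chair would need attack syn-axial to the C4 ethyl, so the new C6–C7 bond ends up axial and trans to C4-Et and C3-CH2CO2Me, which is the target arrangement (descriptor R in 25 only because C7 outranks C5 while it carries CO2H). The order of bond formation, not size, thus tells apart the two nearly equal alkyl groups on C6, while the ketene acetal geometry and the new C7 center need no control because C7 becomes CH2 in step 19, and C8 and C10 are spectators. The step needs exocyclic rather than endocyclic C–O ionisation and survival of O–O and the ester, which low temperature, a catalytic silyl Lewis acid and a neutral π-nucleophile (which does not attack peroxide oxygen as organometallic reagents would) should secure.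

Step 19
Reactants: 25 (3S,5S)-2-[(3R,5S,6S)-3,5-diethyl-6-(2-methoxy-2-oxoethyl)-1,2-dioxan-3-yl]-3-ethyl-5-methylnonanoic acid
Product: 28 methyl 2-[(3S,4S,6S)-4,6-diethyl-6-[(2S,4S)-2-ethyl-4-methyloctyl]-1,2-dioxan-3-yl]acetate, via acid chloride 26 (not isolated), via thiohydroxamate ester 27 (not isolated)
Conditions: (COCl)2, DMF (cat.), CH2Cl2, 0 °C, evaporate; sodium pyrithione, DMAP (cat.), t-BuSH (10 equiv), CH2Cl2, 0 °C, dark, then W lamp
Reagents that add atoms: none
Why: Barton reductive decarboxylation removes the helper as CO2 and turns both C7 epimers into the same CH2. The secondary C7 radical should take H from concentrated t-BuSH faster than it attacks O1, because the axial C7 has a C7–C6–O1–O2 dihedral near 60° that forbids collinear homolytic displacement, as supported by the known hydride reductions of β-iodo and β-mercurio peroxides.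

**Compound list**
1 | (R)-4-benzyl-1,3-oxazolidin-2-one | O=C1N[C@H](Cc2ccccc2)CO1 | starting material
2 | butanoyl chloride | CCCC(=O)Cl | starting material
3 | (R)-4-benzyl-3-butanoyl-1,3-oxazolidin-2-one | CCCC(=O)N1[C@H](Cc2ccccc2)COC1=O | intermediate
4 | 2-(bromomethyl)but-1-ene | CCC(=C)CBr | starting material
5 | (R)-4-benzyl-3-[(2S)-2-ethyl-4-methylidenehexanoyl]-1,3-oxazolidin-2-one | CCC(=C)C[C@H](CC)C(=O)N1[C@H](Cc2ccccc2)COC1=O | intermediate
6 | (2S)-2-ethyl-4-methylidenehexan-1-ol | CCC(=C)C[C@H](CC)CO | intermediate
7 | (2S)-2-ethyl-4-methylidenehexanal | CCC(=C)C[C@H](CC)C=O | intermediate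
8 | allenylboronic acid pinacol ester | C=C=CB1OC(C)(C)C(C)(C)O1 | starting material
9 | (4R,5S)-5-ethyl-7-methylidenenon-1-yn-4-ol | C#CC[C@@H](O)[C@@H](CC)CC(=C)CC | intermediate
10 | (4R,5S)-5-ethyl-7-methylidenenon-1-yn-4-yl methanesulfonate | C#CC[C@@H](OS(C)(=O)=O)[C@@H](CC)CC(=C)CC | intermediate
11 | (4R,5S)-5-ethyl-7-hydroperoxy-7-methoxynon-1-yn-4-yl methanesulfonate, ketal epimers | C#CC[C@@H](OS(C)(=O)=O)[C@@H](CC)CC(CC)(OC)OO | intermediate
12 | (3S,4S)-4,6-diethyl-6-methoxy-3-(prop-2-yn-1-yl)-1,2-dioxane, C6 anomers | C#CC[C@@H]1OOC(CC)(OC)C[C@@H]1CC | intermediate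
13 | 2-[(3S,4S)-4,6-diethyl-6-methoxy-1,2-dioxan-3-yl]acetic acid, C6 anomers | OC(=O)C[C@@H]1OOC(CC)(OC)C[C@@H]1CC | intermediate
14 | methyl 2-[(3S,4S)-4,6-diethyl-6-methoxy-1,2-dioxan-3-yl]acetate, C6 anomers | COC(=O)C[C@@H]1OOC(CC)(OC)C[C@@H]1CC | intermediate
15 | (E)-hept-2-enoic acid | CCCC/C=C/C(=O)O | starting material
16 | S-ethyl (E)-hept-2-enethioate | CCCC/C=C/C(=O)SCC | intermediate
17 | S-ethyl (3S)-3-methylheptanethioate | CCCC[C@H](C)CC(=O)SCC | intermediate
18 | (3S)-3-methylheptanal | CCCC[C@H](C)CC=O | intermediate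
19 | methyl (2E,5S)-5-methylnon-2-enoate | CCCC[C@H](C)C/C=C/C(=O)OC | intermediate
20 | methyl (3S,5S)-3-ethyl-5-methylnonanoate | CCCC[C@H](C)C[C@H](CC)CC(=O)OC | intermediate
21 | (3S,5S)-3-ethyl-5-methylnonanoic acid | CCCC[C@H](C)C[C@H](CC)CC(=O)O | intermediate
22 | (3S,5S)-3-ethyl-5-methyl-1,1-bis(trimethylsilyloxy)non-1-ene | CCCC[C@H](C)C[C@H](CC)C=C(O[Si](C)(C)C)O[Si](C)(C)C | intermediate
23 | (3S,4S)-4,6-diethyl-3-(2-methoxy-2-oxoethyl)-4,5-dihydro-3H-1,2-dioxin-1-ium triflate (ring peroxycarbenium ion, C6=O1+) | CCC1=[O+]O[C@@H](CC(=O)OC)[C@@H](CC)C1.[O-]S(=O)(=O)C(F)(F)F | intermediate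
24 | trimethylsilyl ester of 25, C7 epimers | CCCC[C@H](C)C[C@H](CC)C(C(=O)O[Si](C)(C)C)[C@@]1(CC)C[C@H](CC)[C@H](CC(=O)OC)OO1 | intermediate
25 | (3S,5S)-2-[(3R,5S,6S)-3,5-diethyl-6-(2-methoxy-2-oxoethyl)-1,2-dioxan-3-yl]-3-ethyl-5-methylnonanoic acid, C7 epimers | CCCC[C@H](C)C[C@H](CC)C(C(=O)O)[C@@]1(CC)C[C@H](CC)[C@H](CC(=O)OC)OO1 | intermediate
26 | acid chloride of 25 | CCCC[C@H](C)C[C@H](CC)C(C(=O)Cl)[C@@]1(CC)C[C@H](CC)[C@H](CC(=O)OC)OO1 | intermediate
27 | 2-thioxopyridin-1(2H)-yl ester of 25 | CCCC[C@H](C)C[C@H](CC)C(C(=O)ON2C=CC=CC2=S)[C@@]1(CC)C[C@H](CC)[C@H](CC(=O)OC)OO1 | intermediate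
28 | methyl 2-[(3S,4S,6S)-4,6-diethyl-6-[(2S,4S)-2-ethyl-4-methyloctyl]-1,2-dioxan-3-yl]acetate | CCCC[C@H](C)C[C@H](CC)C[C@@]1(CC)C[C@H](CC)[C@H](CC(=O)OC)OO1 | target

Total steps: 19. Longest linear sequence: 12 (steps 1–10, 18, 19).

**Steps most likely to fail**

Step 18. Bond formation between the tertiary ring cation and the sec-alkyl-substituted C7 may be slow. Proton loss from C5, endocyclic C6–O1 ionisation or acid-induced O–O heterolysis could then take over. With so reactive a ketene acetal the axial preference may also erode.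
- The fallback sets out from thioester 17 and peroxyketal 14 and comes back at 28.
- It replaces the helper-bearing nucleophile with an allylsilane that attacks through an unsubstituted CH2 terminus (Hosomi–Sakurai-type substitution).
- Thioester 17 would react with [1-(trimethylsilyl)ethyl]magnesium chloride under Fe(acac)3 catalysis to give the α-silyl ketone (5S)-5-methyl-2-(trimethylsilyl)nonan-3-one F1.
- Wittig methylenation with Ph3P=CH2 would give the allylsilane trimethyl[(5S)-5-methyl-3-methylidenenonan-2-yl]silane F2.
- F2 with 14 and catalytic TMSOTf at −78 °C should give methyl 2-[(3S,4S,6R)-4,6-diethyl-6-[(4S)-2-ethylidene-4-methyloctyl]-1,2-dioxan-3-yl]acetate F3, under the same axial control at C6.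
- Diimide, or a Mn-hydride HAT hydrogenation, would then saturate the C8 alkene to 28 and its C8 epimer, which have to be separated. This path therefore gives up control at C8.

Step 19. Activation of the very hindered acid may lag. The C7 radical may also attack O1 with O–O cleavage (oxirane formation) before it is reduced.
- The fallback sets out from 25 (through 27) and comes back at 28. It splits the event into halodecarboxylation and hydrodehalogenation.
- Photolysis of 27 in the presence of CHI3 traps the radical by iodine-atom transfer, which is faster than hydrogen transfer from a thiol. It gives methyl 2-[(3S,4S,6R)-4,6-diethyl-6-[(2S,4S)-2-ethyl-1-iodo-4-methyloctyl]-1,2-dioxan-3-yl]acetate F4.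
- Bu3SnH with Et3B/air at −78 °C would then remove iodine. This reaction type is documented for β-iodo peroxides, and the low temperature disfavours the homolytic displacement at oxygen.

Step 8. E2 loss of the mesylate toward the propargylic C2 hydrogens, or slow substitution next to the branched C4, may compete with the 6-exo-tet closure.
- The fallback sets out from aldehyde 7 and comes back at 14. It closes O2–C3 by conjugate addition instead of substitution.
- Wittig reaction of 7 with Ph3P=CHCO2Me gives methyl (2E,4S)-4-ethyl-6-methylideneoct-2-enoate F5.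
- Ozonolysis in MeOH, selective for the electron-rich alkene, gives methyl (2E,4S)-4-ethyl-6-hydroperoxy-6-methoxyoct-2-enoate F6.
- Et2NH in CF3CH2OH then triggers the intramolecular oxa-Michael addition to 14 and its C3 epimer.
- C3 is then under substrate control only, which may favour the 3,4-trans isomer, so separation is required.

**Further compounds**
F1 | step 18 | (5S)-5-methyl-2-(trimethylsilyl)nonan-3-one | CCCC[C@H](C)CC(=O)C(C)[Si](C)(C)C
F2 | step 18 | trimethyl[(5S)-5-methyl-3-methylidenenonan-2-yl]silane | CCCC[C@H](C)CC(=C)C(C)[Si](C)(C)C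
F3 | step 18 | methyl 2-[(3S,4S,6R)-4,6-diethyl-6-[(4S)-2-ethylidene-4-methyloctyl]-1,2-dioxan-3-yl]acetate | CCCC[C@H](C)CC(=CC)C[C@@]1(CC)C[C@H](CC)[C@H](CC(=O)OC)OO1
F4 | step 19 | methyl 2-[(3S,4S,6R)-4,6-diethyl-6-[(2S,4S)-2-ethyl-1-iodo-4-methyloctyl]-1,2-dioxan-3-yl]acetate | CCCC[C@H](C)C[C@H](CC)C(I)[C@@]1(CC)C[C@H](CC)[C@H](CC(=O)OC)OO1
F5 | step 8 | methyl (2E,4S)-4-ethyl-6-methylideneoct-2-enoate | CCC(=C)C[C@H](CC)/C=C/C(=O)OC
F6 | step 8 | methyl (2E,4S)-4-ethyl-6-hydroperoxy-6-methoxyoct-2-enoate | CCC(OC)(OO)C[C@H](CC)/C=C/C(=O)OC
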